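Sunday's flask holds 12700 substrate for each free catalyst, so you can treat the catalyst as a wheel and ask how fast it turns.

* [target] at the end for Sunday's, Tuesday's, Wednesday's, Monday's, Thursday's, in this order
* the shape of the row from first to last (falls, then rises / falls all the way / rises all the way / rises, then falls / hardly changes)

| setting | Sunday's | Tuesday's | Wednesday's | Monday's | Thursday's |
|---|---|---|---|---|---|
| substrate | 0.019 M | 0.019 M | 0.019 M | 0.019 M | 0.019 M |
| partner | 0.0285 M | 0.0285 M | 0.0285 M | 0.0285 M | 0.0285 M |
| free catalyst | 1.5 µM | 3.0 µM | 6.0 µM | 12 µM | 25 µM |
| time | 80 s | 80 s | 80 s | 80 s | 80 s |

    partner + catalyst intermediate B → catalyst intermediate C (k1 = 1.9 × 10⁵ /M/s)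
    target ⇌ isomer of the product (K2 = 19, k2 = 0.023 /s)
    catalyst intermediate A → catalyst intermediate B (k3 = 45 /s)
    partner ⇌ dormant form (K4 = 0.56, k4 = 0.014 /s)
    catalyst intermediate C ⇌ free catalyst + target (K5 = 0.0079 M, k5 = 57 /s)
    substrate + free catalyst → catalyst intermediate A (k6 = 12000 /M/s)

- "hardly changes" means that all values lie within two and a half points (for a concentration: within two and a half percent of the largest)
- run time (Sunday's): 80 s

Freeze the charge and walk once round the wheel. You wait 0.00439 s for substrate, 0.0222 s in catalyst intermediate A, 1.85 × 10⁻⁴ s for partner and 0.0175 s for catalyst intermediate C to release target. Their sum is 0.0443 s: the turn time, the seconds one catalyst needs per cycle at the charge. At the charge the wait in catalyst intermediate A is the longest and the wait in catalyst intermediate C comes next, so these two forms are the resting states of this frozen picture.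

So, at the frozen pace, Sunday's flask should convert a fraction 0.00178 /s of its substrate charge, or 14.2% over the run. Target drains meanwhile at 0.023 /s, and the constant of the back-flow is far smaller, so for this estimate you can ignore it. A steady feed into that drain leaves standing what was made in 36.6 s, less than the run. That puts Sunday's target at 6.51% of the charge, or 0.00124 M. Tuesday's comes to 13.0% and Wednesday's to 26.0%.

At the frozen pace the charge clears in 70.2 s on Monday's and 33.7 s on Thursday's, both inside the run. Feed until then and let target drain afterwards: Monday's gives 39.6% and Thursday's 24.0%, so I commit to a row that rises, then falls.

The weak link is the frozen turn time. The wait for substrate stretches as substrate falls, and target binding back multiplies it by one plus target over 0.0079 M. With my reckoned end values for Sunday's flask the turn time becomes 0.0459 s, just 3.45% longer. My clearing times for Monday's and Thursday's lie inside the run, so in those two flasks substrate should fall further than in Sunday's, the stretch should be larger and clearing should come later, which should lower my Monday's value and raise my Thursday's.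

The forecast gives 0.00123 M, 0.0024 M, 0.0045 M, 0.0069 M and 0.0058 M, shape rises, then falls, and says of Thursday's flask that “the substrate is gone by about 60 s, and target then decays to its isomer”. Its Monday's value is lower than mine and its Thursday's higher.

The flask gives 0.00124 M, 0.00241 M, 0.00450 M, 0.00696 M and 0.00564 M: rises, then falls. The row turns at 14 µM, above Monday's charge and below Thursday's, so the fall in the shape needs a last flask beyond that concentration. Sunday's flask ends with 86% of its substrate charge still unbound, and the turn time reckoned 85.8%. Stretched with Monday's end readings, substrate 13.1% and target 36.7%, the turn time is 0.103 s. The wait in catalyst intermediate A makes up 21.5% of that, and Monday's holds 21.5% of its catalyst as catalyst intermediate A.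

The constants were chosen freely; no experiment stands behind them.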